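**Retrosynthetic overview**

- Labels: C1 lactone C=O, C2 its CH2, C3 fusion CH on the ether O, C4 fusion C (CH3, lactone O), C5 CH2, C6 C(CH3)(chain), C7–C18 chain; ring A = oxolane (O, C3, C4, C5, C6), ring B = γ-lactone (O, C1, C2, C3, C4).
- Feature used: in ring A, C3 holds the ring oxygen and the C2–C1 arm beside the oxygenated C4. This is a masked 2-allyloxolan-3-one: the allyl arm is C2–C1 plus one carbon to be cut off, and the C4 ketone is the carbinol precursor.
- Late disconnections: C7=C8 (Wittig, then hydrogenation); ring B C1–O (ozonolysis of the allyl arm, lactol oxidation); C4–CH3 (MeMgBr/CeCl3 on the C4 ketone).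
- Key disconnection: O–C3 and C3–C2 of ring A, made together from an allyl ether diazoketone by copper carbenoid capture at the C6 ether oxygen and [2,3] shift. The diazoketone comes from (R)-citramalic acid, which supplies C4–C7 and the C6 stereocentre.
- Ring order: ring A in step 7, ring B in steps 9 and 10.

Key step: step 7

Assumption: allyl 2,2,2-trichloroacetimidate (5) is used as a purchased reagent; it is otherwise one step from allyl alcohol and Cl3CCN.

Note on descriptors: C6 keeps the same spatial arrangement throughout. Its CIP label is R while C7 is CH2O, CHO or vinylic, and becomes S in the target only because the ranking of its substituents changes.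

**Route**

Step 1
Reactants: 1 (R)-citramalic acid [(2R)-2-hydroxy-2-methylbutanedioic acid]
Product: 2 dimethyl (2R)-2-hydroxy-2-methylbutanedioate
Conditions: MeOH, H2SO4 (cat.), reflux
Reagents that add atoms: methanol, CO
Why: Fischer esterification converts both carboxyl groups to methyl esters without touching the tertiary carbinol stereocentre (C6), which carries no acidic hydrogen.

Step 2
Reactants: 2 dimethyl (2R)-2-hydroxy-2-methylbutanedioate
Product: 3 methyl (3R)-3,4-dihydroxy-3-methylbutanoate
Conditions: BH3·SMe2 (1.05 equiv), NaBH4 (5 mol%), THF, 0 °C to rt; MeOH quench; crude used directly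
Reagents that add atoms: none
Why: Hydroxyl-directed borane reduction of an α-hydroxy ester: the tertiary OH forms an alkoxyborane that, activated by catalytic NaBH4, delivers hydride through a five-membered chelate to the adjacent ester only, so the CH2CO2Me ester (future C4) survives and C6 is untouched.

Step 3
Reactants: 3 methyl (3R)-3,4-dihydroxy-3-methylbutanoate
Product: 4 methyl (3R)-4-[(tert-butyldiphenylsilyl)oxy]-3-hydroxy-3-methylbutanoate
Conditions: t-BuPh2SiCl, imidazole, CH2Cl2, 0 °C to rt
Reagents that add atoms: tert-butyl(chloro)diphenylsilane, CC(C)(C)[Si](Cl)(c1ccccc1)c1ccccc1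
Why: Silyl ether formation is selective for the unhindered primary hydroxyl over the tertiary one, and the bulky, acid-stable silyl group is the steric control element for step 7.

Step 4
Reactants: 4 methyl (3R)-4-[(tert-butyldiphenylsilyl)oxy]-3-hydroxy-3-methylbutanoate; 5 allyl 2,2,2-trichloroacetimidate
Product: 6 methyl (3R)-4-[(tert-butyldiphenylsilyl)oxy]-3-methyl-3-(prop-2-en-1-yloxy)butanoate
Conditions: TfOH (10 mol%), cyclohexane/CH2Cl2 2:1, 0 °C to rt
Reagents that add atoms: none
Why: Brønsted-acid-catalysed O-alkylation with a trichloroacetimidate etherifies the tertiary hydroxyl without forming its alkoxide, so retro-aldol cleavage, β-elimination and 1,4-silyl migration of this β-hydroxy ester are avoided, and the C6–O bond is not broken so configuration is retained.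

Step 5
Reactants: 6 methyl (3R)-4-[(tert-butyldiphenylsilyl)oxy]-3-methyl-3-(prop-2-en-1-yloxy)butanoate
Product: 7 (3R)-4-[(tert-butyldiphenylsilyl)oxy]-3-methyl-3-(prop-2-en-1-yloxy)butanoic acid
Conditions: LiOH·H2O, THF/MeOH/H2O, rt; then 1 M HCl to pH 3
Reagents that add atoms: lithium hydroxide, [Li+].[OH-]
Why: Ester saponification at room temperature should be faster than E1cB loss of the β-allyloxy group and leaves the silyl ether intact.

Step 6
Reactants: 7 (3R)-4-[(tert-butyldiphenylsilyl)oxy]-3-methyl-3-(prop-2-en-1-yloxy)butanoic acid; 8 (trimethylsilyl)diazomethane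
Product: 10 (4R)-5-[(tert-butyldiphenylsilyl)oxy]-1-diazo-4-methyl-4-(prop-2-en-1-yloxy)pentan-2-one, via acid chloride 9 (not isolated)
Conditions: (COCl)2, DMF (cat.), CH2Cl2, 0 °C to rt, evaporate; then Me3SiCHN2 (2 equiv), MeCN/THF 1:1, 0 °C to rt
Reagents that add atoms: none
Why: Acid chloride formation followed by C-acylation of the diazoalkane (the first stage of an Arndt–Eistert sequence) gives the terminal diazoketone, the silyl group leaving as Me3SiCl, under conditions to which neither ether is sensitive.

Step 7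
Reactants: 10 (4R)-5-[(tert-butyldiphenylsilyl)oxy]-1-diazo-4-methyl-4-(prop-2-en-1-yloxy)pentan-2-one
Product: 12 (2S,5R)-5-{[(tert-butyldiphenylsilyl)oxy]methyl}-5-methyl-2-(prop-2-en-1-yl)oxolan-3-one, via oxonium ylide 11 (not isolated)
Conditions: Cu(acac)2 (5 mol%), CH2Cl2, reflux, slow addition of 10
Reagents that add atoms: none
Why: Cu(acac)2 (a divalent copper precatalyst, reduced by the diazo compound to the active monovalent copper species) expels N2 from 10 and gives an electrophilic copper carbenoid at C3, which is captured by a lone pair of the C6 allyl ether oxygen to form the five-membered cyclic oxonium ylide 11; the allyl group then moves from oxygen to C3 by a [2,3]-sigmatropic shift through an envelope transition state, so that the O–C3 and C3–C2 bonds are both made in this step. The closest known reaction type is exactly this copper-catalysed tandem oxonium ylide formation and [2,3] rearrangement of allyloxy diazoketones to 2-allyloxolan-3-ones. Ring A closes by attack of the ether oxygen on the carbenoid carbon in a 5-exo sense (Cu=C3 bond outside the new ring of O, C3, C4, C5 and C6). The new stereocentre C3 is controlled by the quaternary C6 centre inherited from citramalic acid: in 11 the O-allyl group should lie on the ring face away from the bulky CH2OSi(t-Bu)Ph2 group and the suprafacial shift keeps it on that face, so allyl should end cis to the C6 methyl (2S). The step needs ylide formation to outrun C–H insertion into the OCH2 groups, cyclopropanation of the allyl alkene and a [1,2] shift; the copper catalyst (in place of Rh2(OAc)4, which favours C–H insertion), the five-membered size of the ylide ring and the allyl migrating group secure this. Should the C3 epimer form as well, it should be separable by chromatography and can be re-equilibrated through the enol with a mild base.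

Step 8
Reactants: 12 (2S,5R)-5-{[(tert-butyldiphenylsilyl)oxy]methyl}-5-methyl-2-(prop-2-en-1-yl)oxolan-3-one
Product: 13 (2S,3S,5R)-5-{[(tert-butyldiphenylsilyl)oxy]methyl}-3,5-dimethyl-2-(prop-2-en-1-yl)oxolan-3-ol
Conditions: MeMgBr, CeCl3 (anhydrous), THF, −78 °C
Reagents that add atoms: methylmagnesium bromide, C[Mg]Br
Why: Organocerium 1,2-addition to the ketone: the weakly basic reagent suppresses enolisation of the α-alkoxy ketone and should approach C4 from the face anti to the adjacent C3 allyl group, placing the new methyl trans and the new hydroxyl cis to allyl (3S).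

Step 9
Reactants: 13 (2S,3S,5R)-5-{[(tert-butyldiphenylsilyl)oxy]methyl}-3,5-dimethyl-2-(prop-2-en-1-yl)oxolan-3-ol
Product: 16 (3aS,5R,6aS)-5-{[(tert-butyldiphenylsilyl)oxy]methyl}-5,6a-dimethylhexahydrofuro[3,2-b]furan-2-ol (anomer mixture), via ozonide 14 (not isolated), via hydroxy aldehyde 15 (not isolated)
Conditions: O3, CH2Cl2, −78 °C; then PPh3, −78 °C to rt
Reagents that add atoms: ozone, [O-][O+]=O
Why: Ozonolysis with reductive work-up cleaves the terminal alkene to the C1 aldehyde, which is captured at once by the cis C4 hydroxyl as the five-membered lactol of ring B (only the cis-fused bicycle is possible), so that C2–C1 come from the allyl arm.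

Step 10
Reactants: 16 (3aS,5R,6aS)-5-{[(tert-butyldiphenylsilyl)oxy]methyl}-5,6a-dimethylhexahydrofuro[3,2-b]furan-2-ol
Product: 17 (3aS,5R,6aS)-5-{[(tert-butyldiphenylsilyl)oxy]methyl}-5,6a-dimethyltetrahydrofuro[3,2-b]furan-2(3H)-one
Conditions: (n-Pr4N)RuO4 (5 mol%), NMO, 4 Å MS, CH2Cl2, rt
Reagents that add atoms: none
Why: Catalytic perruthenate oxidation (Ley–Griffith conditions) converts the lactol to the γ-lactone under neutral conditions that tolerate the silyl ether, and no stereocentre is affected because the anomeric carbon becomes the carbonyl.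

Step 11
Reactants: 17 (3aS,5R,6aS)-5-{[(tert-butyldiphenylsilyl)oxy]methyl}-5,6a-dimethyltetrahydrofuro[3,2-b]furan-2(3H)-one
Product: 18 (3aS,5R,6aS)-5-(hydroxymethyl)-5,6a-dimethyltetrahydrofuro[3,2-b]furan-2(3H)-one
Conditions: Bu4NF, AcOH (1:1), THF, rt to 40 °C
Reagents that add atoms: none
Why: Fluoride-mediated cleavage of the Si–O bond, buffered with acetic acid so that the lactone enolate cannot expel the C3 ether oxygen by E1cB, frees the neopentyl primary alcohol.

Step 12
Reactants: 18 (3aS,5R,6aS)-5-(hydroxymethyl)-5,6a-dimethyltetrahydrofuro[3,2-b]furan-2(3H)-one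
Product: 19 (3aS,5R,6aS)-5,6a-dimethyl-2-oxohexahydrofuro[3,2-b]furan-5-carbaldehyde (lactone numbering kept)
Conditions: Dess–Martin periodinane, CH2Cl2, rt
Reagents that add atoms: none
Why: Dess–Martin oxidation gives the aldehyde under mild conditions, and because its α-carbon C6 is quaternary it can neither enolise nor epimerise.

Step 13
Reactants: 20 11-phenylundecanoic acid
Product: 21 11-phenylundecan-1-ol
Conditions: BH3·THF, THF, 0 °C to rt; aqueous work-up
Reagents that add atoms: none
Why: Borane reduction of a carboxylic acid to the primary alcohol is chemoselective and does not affect the phenyl ring.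

Step 14
Reactants: 21 11-phenylundecan-1-ol
Product: 22 (11-bromoundecyl)benzene
Conditions: CBr4, PPh3, CH2Cl2, 0 °C to rt
Reagents that add atoms: carbon tetrabromide, BrC(Br)(Br)Br
Why: Appel bromination converts the primary alcohol to the bromide by SN2 displacement of the phosphonium-activated oxygen.

Step 15
Reactants: 22 (11-bromoundecyl)benzene
Product: 23 (11-phenylundecyl)triphenylphosphonium bromide
Conditions: PPh3, MeCN, reflux
Reagents that add atoms: triphenylphosphine, c1ccc(cc1)P(c1ccccc1)c1ccccc1
Why: SN2 quaternisation of triphenylphosphine by the primary bromide gives the Wittig salt.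

Step 16
Reactants: 19 (3aS,5R,6aS)-5,6a-dimethyl-2-oxohexahydrofuro[3,2-b]furan-5-carbaldehyde; 23 (11-phenylundecyl)triphenylphosphonium bromide
Product: 25 (3aS,5R,6aS)-5,6a-dimethyl-5-(12-phenyldodec-1-en-1-yl)tetrahydrofuro[3,2-b]furan-2(3H)-one (mainly Z expected), via phosphorus ylide 24 (not isolated)
Conditions: NaN(SiMe3)2, THF, 0 °C (ylide from 23); then 19, −78 °C to rt
Reagents that add atoms: none
Why: Wittig olefination: the non-stabilised ylide should add to the unenolisable aldehyde far faster than to the lactone at low temperature, and the alkene geometry is irrelevant because the double bond is hydrogenated next.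

Step 17
Reactants: 25 (3aS,5R,6aS)-5,6a-dimethyl-5-(12-phenyldodec-1-en-1-yl)tetrahydrofuro[3,2-b]furan-2(3H)-one
Product: 26 plakortone L, (3aS,5S,6aS)-5,6a-dimethyl-5-(12-phenyldodecyl)tetrahydrofuro[3,2-b]furan-2(3H)-one
Conditions: H2 (1 atm), Pd/C, EtOAc, rt
Reagents that add atoms: none
Why: Heterogeneous catalytic hydrogenation saturates the disubstituted alkene in a neutral solvent, where the lactone, the unactivated phenyl ring and the allylic C6–O bond should be left alone, and gives the target with all three stereocentres unchanged.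

**Compound list**

1 | (R)-citramalic acid | C[C@](O)(C(O)=O)CC(O)=O | starting material
2 | dimethyl (2R)-2-hydroxy-2-methylbutanedioate | C[C@](O)(C(=O)OC)CC(=O)OC | intermediate
3 | methyl (3R)-3,4-dihydroxy-3-methylbutanoate | C[C@](O)(CO)CC(=O)OC | intermediate
4 | methyl (3R)-4-[(tert-butyldiphenylsilyl)oxy]-3-hydroxy-3-methylbutanoate | C[C@](O)(CO[Si](c1ccccc1)(c1ccccc1)C(C)(C)C)CC(=O)OC | intermediate
5 | allyl 2,2,2-trichloroacetimidate | C=CCOC(=N)C(Cl)(Cl)Cl | starting material
6 | methyl (3R)-4-[(tert-butyldiphenylsilyl)oxy]-3-methyl-3-(prop-2-en-1-yloxy)butanoate | C[C@](OCC=C)(CO[Si](c1ccccc1)(c1ccccc1)C(C)(C)C)CC(=O)OC | intermediate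
7 | (3R)-4-[(tert-butyldiphenylsilyl)oxy]-3-methyl-3-(prop-2-en-1-yloxy)butanoic acid | C[C@](OCC=C)(CO[Si](c1ccccc1)(c1ccccc1)C(C)(C)C)CC(=O)O | intermediate
8 | (trimethylsilyl)diazomethane | C[Si](C)(C)C=[N+]=[N-] | starting material
9 | (3R)-4-[(tert-butyldiphenylsilyl)oxy]-3-methyl-3-(prop-2-en-1-yloxy)butanoyl chloride | C[C@](OCC=C)(CO[Si](c1ccccc1)(c1ccccc1)C(C)(C)C)CC(=O)Cl | intermediate
10 | (4R)-5-[(tert-butyldiphenylsilyl)oxy]-1-diazo-4-methyl-4-(prop-2-en-1-yloxy)pentan-2-one | [N-]=[N+]=CC(=O)C[C@](C)(CO[Si](c1ccccc1)(c1ccccc1)C(C)(C)C)OCC=C | intermediate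
11 | cyclic oxonium ylide, (5R)-1-allyl-5-{[(tert-butyldiphenylsilyl)oxy]methyl}-5-methyl-3-oxooxolan-1-ium-2-ide | C=CC[O+]1[CH-]C(=O)C[C@]1(C)CO[Si](c2ccccc2)(c2ccccc2)C(C)(C)C | intermediate
12 | (2S,5R)-5-{[(tert-butyldiphenylsilyl)oxy]methyl}-5-methyl-2-(prop-2-en-1-yl)oxolan-3-one | C=CC[C@@H]1O[C@@](C)(CO[Si](c2ccccc2)(c2ccccc2)C(C)(C)C)CC1=O | intermediate
13 | (2S,3S,5R)-5-{[(tert-butyldiphenylsilyl)oxy]methyl}-3,5-dimethyl-2-(prop-2-en-1-yl)oxolan-3-ol | C=CC[C@@H]1O[C@@](C)(CO[Si](c2ccccc2)(c2ccccc2)C(C)(C)C)C[C@]1(C)O | intermediate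
14 | ozonide, (2S,3S,5R)-5-{[(tert-butyldiphenylsilyl)oxy]methyl}-3,5-dimethyl-2-(1,2,4-trioxolan-3-ylmethyl)oxolan-3-ol | C3(OCOO3)C[C@@H]1O[C@@](C)(CO[Si](c2ccccc2)(c2ccccc2)C(C)(C)C)C[C@]1(C)O | intermediate
15 | 2-[(2S,3S,5R)-5-{[(tert-butyldiphenylsilyl)oxy]methyl}-3-hydroxy-3,5-dimethyloxolan-2-yl]acetaldehyde | O=CC[C@@H]1O[C@@](C)(CO[Si](c2ccccc2)(c2ccccc2)C(C)(C)C)C[C@]1(C)O | intermediate
16 | (3aS,5R,6aS)-5-{[(tert-butyldiphenylsilyl)oxy]methyl}-5,6a-dimethylhexahydrofuro[3,2-b]furan-2-ol (anomer mixture) | C[C@]1(CO[Si](c3ccccc3)(c3ccccc3)C(C)(C)C)C[C@]2(C)OC(O)C[C@@H]2O1 | intermediate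
17 | (3aS,5R,6aS)-5-{[(tert-butyldiphenylsilyl)oxy]methyl}-5,6a-dimethyltetrahydrofuro[3,2-b]furan-2(3H)-one | C[C@]1(CO[Si](c3ccccc3)(c3ccccc3)C(C)(C)C)C[C@]2(C)OC(=O)C[C@@H]2O1 | intermediate
18 | (3aS,5R,6aS)-5-(hydroxymethyl)-5,6a-dimethyltetrahydrofuro[3,2-b]furan-2(3H)-one | C[C@]1(CO)C[C@]2(C)OC(=O)C[C@@H]2O1 | intermediate
19 | (3aS,5R,6aS)-5,6a-dimethyl-2-oxohexahydrofuro[3,2-b]furan-5-carbaldehyde | C[C@]1(C=O)C[C@]2(C)OC(=O)C[C@@H]2O1 | intermediate
20 | 11-phenylundecanoic acid | OC(=O)CCCCCCCCCCc1ccccc1 | starting material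
21 | 11-phenylundecan-1-ol | OCCCCCCCCCCCc1ccccc1 | intermediate
22 | (11-bromoundecyl)benzene | BrCCCCCCCCCCCc1ccccc1 | intermediate
23 | (11-phenylundecyl)triphenylphosphonium bromide | [Br-].c1ccccc1CCCCCCCCCCC[P+](c1ccccc1)(c1ccccc1)c1ccccc1 | intermediate
24 | (11-phenylundecylidene)triphenylphosphorane | c1ccccc1CCCCCCCCCCC=P(c1ccccc1)(c1ccccc1)c1ccccc1 | intermediate
25 | (3aS,5R,6aS)-5,6a-dimethyl-5-(12-phenyldodec-1-en-1-yl)tetrahydrofuro[3,2-b]furan-2(3H)-one (alkene geometry not fixed) | C[C@]1(C=CCCCCCCCCCCc3ccccc3)C[C@]2(C)OC(=O)C[C@@H]2O1 | intermediate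
26 | plakortone L, (3aS,5S,6aS)-5,6a-dimethyl-5-(12-phenyldodecyl)tetrahydrofuro[3,2-b]furan-2(3H)-one | C[C@]1(CCCCCCCCCCCCc2ccccc2)C[C@]2(C)OC(=O)C[C@@H]2O1 | target

**Step count**

Total: 17 steps. Longest linear sequence: 14 steps (steps 1–12, 16 and 17); steps 13–15 prepare the side-chain salt.

**Steps most likely to fail**

Step 7 (key step). What may go wrong: the carbenoid may be diverted into C–H insertion at the OCH2 groups, cyclopropanation or a [1,2] shift. The ylide may also discriminate poorly between the methyl and silyloxymethyl faces of C6, so that allyl is delivered to the wrong face of C3. The fallback sets out from 4 and rejoins the route at 17. It makes rings A and B together by a palladium-mediated hydroxycyclisation–carbonylation–lactonisation instead of the carbenoid route. Ester 4 is converted with MeNH(OMe)·HCl and i-PrMgCl (THF, −20 °C) into (3R)-4-[(tert-butyldiphenylsilyl)oxy]-3-hydroxy-N-methoxy-N,3-dimethylbutanamide F1. MeMgBr then gives (4R)-5-[(tert-butyldiphenylsilyl)oxy]-4-hydroxy-4-methylpentan-2-one F2. Chelation-controlled addition of CH2=CHMgBr (THF, −78 °C), with chromatographic separation of the carbinol epimers, gives (3S,5R)-6-[(tert-butyldiphenylsilyl)oxy]-3,5-dimethylhex-1-ene-3,5-diol F3. Treatment of F3 with PdCl2 (10 mol%), CuCl2, NaOAc and CO (1 atm) in AcOH at rt should let the C6 hydroxyl add to the alkene activated by divalent palladium (5-exo, O–C3 bond). CO then inserts into the C2–Pd bond and the C4 hydroxyl captures the acyl palladium, which can only give the cis-fused lactone 17.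

Step 4. What may go wrong: the hindered, electron-poor tertiary hydroxyl may be alkylated too slowly, so that rearrangement of the imidate to the N-allyl amide or acid-promoted loss of the silyl group wins. The fallback sets out from 4 and rejoins at 6. It replaces Brønsted-acid activation of an imidate by a π-allyl palladium electrophile under neutral conditions (Tsuji–Trost O-allylation): allyl tert-butyl carbonate, Pd2(dba)3 (zerovalent palladium) and dppb in THF at reflux. Decarboxylation releases tert-butoxide, which deprotonates the tertiary alcohol only transiently, and the alkoxide attacks the π-allyl complex to give 6 directly. The fallback makes no new compound (F0).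

Step 8. What may go wrong: methyl may be delivered to the face of C4 syn to the allyl group, because the opposite face carries the silyloxymethyl group on C6, or the ketone may enolise and ring-open by β-elimination. The fallback sets out from 12 and rejoins at 17. It fixes C4 by an iodolactonisation, in which ring fusion and not facial attack decides the configuration. Ozonolysis of 12 (O3, CH2Cl2, −78 °C; PPh3) gives 2-[(2S,5R)-5-{[(tert-butyldiphenylsilyl)oxy]methyl}-5-methyl-3-oxooxolan-2-yl]acetaldehyde F4. Pinnick oxidation (NaClO2, NaH2PO4, 2-methylbut-2-ene, t-BuOH/H2O) gives 2-[(2S,5R)-5-{[(tert-butyldiphenylsilyl)oxy]methyl}-5-methyl-3-oxooxolan-2-yl]acetic acid F5. Non-basic Takai–Lombardo methylenation (Zn, CH2Br2, TiCl4, THF/CH2Cl2) gives 2-[(2S,5R)-5-{[(tert-butyldiphenylsilyl)oxy]methyl}-5-methyl-3-methylideneoxolan-2-yl]acetic acid F6 without epimerising C3. Iodolactonisation (I2, NaHCO3, MeCN) gives (3aS,5R,6aS)-5-{[(tert-butyldiphenylsilyl)oxy]methyl}-6a-(iodomethyl)-5-methyltetrahydrofuro[3,2-b]furan-2(3H)-one F7, since the carboxylate can reach C4 only from the face of its own arm. Radical reduction (Bu3SnH, AIBN, toluene, 80 °C) turns the CH2I group into the C4 methyl of 17.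

**Further compounds**

F1 | step 7 | (3R)-4-[(tert-butyldiphenylsilyl)oxy]-3-hydroxy-N-methoxy-N,3-dimethylbutanamide | C[C@](O)(CO[Si](c1ccccc1)(c1ccccc1)C(C)(C)C)CC(=O)N(C)OC
F2 | step 7 | (4R)-5-[(tert-butyldiphenylsilyl)oxy]-4-hydroxy-4-methylpentan-2-one | C[C@](O)(CO[Si](c1ccccc1)(c1ccccc1)C(C)(C)C)CC(C)=O
F3 | step 7 | (3S,5R)-6-[(tert-butyldiphenylsilyl)oxy]-3,5-dimethylhex-1-ene-3,5-diol | C[C@](O)(CO[Si](c1ccccc1)(c1ccccc1)C(C)(C)C)C[C@](C=C)(C)O
F0 | step 4 | none | none
F4 | step 8 | 2-[(2S,5R)-5-{[(tert-butyldiphenylsilyl)oxy]methyl}-5-methyl-3-oxooxolan-2-yl]acetaldehyde | O=CC[C@@H]1O[C@@](C)(CO[Si](c2ccccc2)(c2ccccc2)C(C)(C)C)CC1=O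
F5 | step 8 | 2-[(2S,5R)-5-{[(tert-butyldiphenylsilyl)oxy]methyl}-5-methyl-3-oxooxolan-2-yl]acetic acid | OC(=O)C[C@@H]1O[C@@](C)(CO[Si](c2ccccc2)(c2ccccc2)C(C)(C)C)CC1=O
F6 | step 8 | 2-[(2S,5R)-5-{[(tert-butyldiphenylsilyl)oxy]methyl}-5-methyl-3-methylideneoxolan-2-yl]acetic acid | OC(=O)C[C@@H]1O[C@@](C)(CO[Si](c2ccccc2)(c2ccccc2)C(C)(C)C)CC1=C
F7 | step 8 | (3aS,5R,6aS)-5-{[(tert-butyldiphenylsilyl)oxy]methyl}-6a-(iodomethyl)-5-methyltetrahydrofuro[3,2-b]furan-2(3H)-one | C[C@]1(CO[Si](c3ccccc3)(c3ccccc3)C(C)(C)C)C[C@]2(CI)OC(=O)C[C@@H]2O1
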